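**Plan**

- Retrosynthesis: the furan is cut last, at O–C2 and at C3–C5(arene), which leaves an ortho-iodophenol and 2-methylbut-3-yn-2-ol. Behind that come the C5–I bond, the O-methyl protecting group and the N1-methyl group (from a methyl carbamate).
- Next the C3a–prenyl bond and the N1–C8a bond are cut together (dearomative prenylation and ring closure of a tryptamine carbamate), then the C3 side chain (oxalylation) and the pyrrole ring of the indole (Bartoli).
- Forward: benzene → indole → tryptamine carbamate → pyrrolidine ring closed during dearomatisation → N-methyl amine, free phenol, C5 iodide → furan ring closed last.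
- The C7 bromine is carried from the commercial nitroarene, so after O-demethylation C5 is the only activated ring position and the iodination has no regiochemical choice.
- Stereochemistry: C3a is set by a chiral Pd–phosphoramidite catalyst in the prenylation; C8a follows because the aminal ring can only close cis.
- Enabling feature: the furan oxygen sits on arene C4 and furan C3 on arene C5, with furan C2 carrying the dimethylcarbinol. This is the pattern of an ortho-iodophenol joined to 2-methylbut-3-yn-2-ol.

Key step: step 10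

Assumption: positions are numbered as in 1,2,3,3a,8,8a-hexahydropyrrolo[2,3-b]indole (N1, C3a, C4–C7, N8, C8a), and the target SMILES corresponds to (3aS,8aS). The sense of induction of the phosphoramidite in step 6 is not predicted here; the ligand antipode that gives the (3aS,8aS) series is selected on a test run.

**Step 1**
Reactants: 1 4-bromo-3-nitroanisole
Product: 3 7-bromo-4-methoxy-1H-indole, via 1-bromo-4-methoxy-2-nitrosobenzene 2 (not isolated)
Conditions: CH2=CHMgBr (3.2 equiv), THF, −45 °C; aq. NH4Cl
Reagents that add atoms: vinylmagnesium bromide, C=C[Mg]Br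
Why: Bartoli indole synthesis, in which the ortho bromine steers the [3,3]-sigmatropic shift of the N-aryl-O-vinylhydroxylamine onto the only free ortho carbon, so that the methoxy group ends up at indole C4 and the bromine at C7.

**Step 2**
Reactants: 3 7-bromo-4-methoxy-1H-indole
Product: 5 2-(7-bromo-4-methoxy-1H-indol-3-yl)-2-oxoacetamide, via indol-3-ylglyoxylyl chloride 4 (not isolated)
Conditions: (COCl)2, Et2O, 0 °C; then NH3 (excess), 0 °C → rt
Reagents that add atoms: oxalyl chloride, ClC(=O)C(=O)Cl; ammonia, N
Why: Friedel–Crafts-type C3 acylation of the indole with oxalyl chloride and aminolysis of the acid chloride (first half of the Speeter–Anthony tryptamine synthesis), C3 being the most nucleophilic position of the indole.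

**Step 3**
Reactants: 5 2-(7-bromo-4-methoxy-1H-indol-3-yl)-2-oxoacetamide
Product: 6 2-(7-bromo-4-methoxy-1H-indol-3-yl)ethan-1-amine
Conditions: AlH3 (from LiAlH4/AlCl3 3:1), THF, 0 → 40 °C; aq. NaOH
Reagents that add atoms: none
Why: Alane reduction of the keto amide to the ethylamine (second half of the Speeter–Anthony sequence), chosen because the electrophilic hydride should reduce both carbonyl groups while leaving the aryl bromide alone, unlike LiAlH4 at reflux.

**Step 4**
Reactants: 6 2-(7-bromo-4-methoxy-1H-indol-3-yl)ethan-1-amine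
Product: 7 methyl N-[2-(7-bromo-4-methoxy-1H-indol-3-yl)ethyl]carbamate
Conditions: ClCO2Me, Et3N, CH2Cl2, 0 °C
Reagents that add atoms: methyl chloroformate, COC(=O)Cl
Why: N-acylation of the primary amine to a carbamate, selective because the amine is far more nucleophilic than the indole nitrogen; the carbamate later serves as the cyclising nucleophile and as the latent N-methyl group.

**Step 5**
Reactants: 8 3-methylbut-2-en-1-ol (prenol)
Product: 9 methyl 3-methylbut-2-en-1-yl carbonate
Conditions: ClCO2Me, pyridine, CH2Cl2, 0 °C → rt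
Reagents that add atoms: methyl chloroformate, COC(=O)Cl
Why: O-acylation of a primary allylic alcohol with a chloroformate gives the allylic carbonate that serves as the π-allyl precursor.

**Step 6**
Reactants: 7 methyl N-[2-(7-bromo-4-methoxy-1H-indol-3-yl)ethyl]carbamate; 9 methyl 3-methylbut-2-en-1-yl carbonate
Product: 11 methyl (3aS,8aS)-7-bromo-4-methoxy-3a-(3-methylbut-2-en-1-yl)-3,3a,8,8a-tetrahydropyrrolo[2,3-b]indole-1(2H)-carboxylate, via 3-prenyl-3H-indole carbamate 10 (not isolated)
Conditions: Pd2(dba)3·CHCl3 (2.5 mol %), chiral BINOL-derived phosphoramidite (10 mol %), 9 (1.5 equiv), toluene, 0 °C → rt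
Reagents that add atoms: none
Why: Pd-catalysed asymmetric dearomative allylic alkylation (Tsuji–Trost type) of a 3-substituted indole, in which the indole attacks the unsubstituted terminus of the π-prenyl-Pd complex through C3 on the face fixed by the chiral ligand (setting C3a), and the carbamate N–H then adds to the C=N of 10 on the only face the two-carbon tether allows (setting C8a cis to the prenyl group).

**Step 7**
Reactants: 11 methyl (3aS,8aS)-7-bromo-4-methoxy-3a-(3-methylbut-2-en-1-yl)-3,3a,8,8a-tetrahydropyrrolo[2,3-b]indole-1(2H)-carboxylate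
Product: 12 (3aS,8aS)-7-bromo-4-methoxy-1-methyl-3a-(3-methylbut-2-en-1-yl)-1,2,3,3a,8,8a-hexahydropyrrolo[2,3-b]indole
Conditions: Red-Al (5 equiv), toluene, 80 °C; aq. Rochelle salt
Reagents that add atoms: none
Why: Hydride reduction of a methyl carbamate to an N-methyl amine, with Red-Al chosen to spare the aryl bromide; neither stereocentre can epimerise, since C3a is quaternary and C8a is held cis by the ring fusion.

**Step 8**
Reactants: 12 (3aS,8aS)-7-bromo-4-methoxy-1-methyl-3a-(3-methylbut-2-en-1-yl)-1,2,3,3a,8,8a-hexahydropyrrolo[2,3-b]indole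
Product: 13 (3aS,8aS)-7-bromo-1-methyl-3a-(3-methylbut-2-en-1-yl)-1,2,3,3a,8,8a-hexahydropyrrolo[2,3-b]indol-4-ol
Conditions: NaSEt (5 equiv), DMF (degassed), 120 °C; dil. HCl to pH 7–8
Reagents that add atoms: none
Why: SN2 O-demethylation of an aryl methyl ether by a thiolate, which attacks only the O-methyl carbon and involves no acid that could touch the prenyl alkene or the aminal.

**Step 9**
Reactants: 13 (3aS,8aS)-7-bromo-1-methyl-3a-(3-methylbut-2-en-1-yl)-1,2,3,3a,8,8a-hexahydropyrrolo[2,3-b]indol-4-ol
Product: 14 (3aS,8aS)-7-bromo-5-iodo-1-methyl-3a-(3-methylbut-2-en-1-yl)-1,2,3,3a,8,8a-hexahydropyrrolo[2,3-b]indol-4-ol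
Conditions: NIS (1.0 equiv), TsOH·H2O (1.0 equiv), MeCN, −20 → 0 °C, dark; aq. Na2S2O3/NaHCO3
Reagents that add atoms: N-iodosuccinimide, O=C1CCC(=O)N1I
Why: Electrophilic aromatic iodination, which can only go to C5 because C7 is blocked by bromine and C5 is the one remaining position ortho to the hydroxyl and para to N8; protonating the basic N1 with TsOH beforehand keeps the amine from being oxidised by the N-iodo reagent.

**Step 10**
Reactants: 14 (3aS,8aS)-7-bromo-5-iodo-1-methyl-3a-(3-methylbut-2-en-1-yl)-1,2,3,3a,8,8a-hexahydropyrrolo[2,3-b]indol-4-ol; 15 2-methylbut-3-yn-2-ol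
Product: 17 the target (2-hydroxyprop-2-yl furan fused through O at C4 and carbon at C5 of (3aS,8aS)-7-bromo-1-methyl-3a-prenyl-1,2,3,3a,8,8a-hexahydropyrrolo[2,3-b]indole), via 5-alkynylphenol 16 (not isolated)
Conditions: PdCl2(PPh3)2 (5 mol %), CuI (10 mol %), 15 (1.3 equiv), Et3N/DMF (degassed), rt → 55 °C
Reagents that add atoms: none
Why: This is a Sonogashira coupling followed in the same flask by cycloisomerisation, the standard one-pot route from ortho-iodophenols and terminal alkynes to 2-substituted benzofurans. Pd(0) inserts into the C5–I bond, the copper acetylide of 15 transmetalates, and reductive elimination forms the C5–C(sp) bond of alkynylphenol 16. The C4 phenoxide then adds to the Cu- or Pd-coordinated alkyne in a 5-endo-dig oxycyclisation, the only closure geometrically open to an ortho-alkynylphenol, so oxygen bonds to the carbinol-bearing alkyne carbon, which becomes furan C2, and protodemetalation releases the furan. No stereocentre is formed, and C3a and C8a are untouched because the medium is neither acidic nor reducing. The step needs oxidative addition at C–I in preference to C–Br; this should be secured by the large intrinsic rate difference at or below 55 °C with a PPh3-ligated catalyst, by the electron-rich position of the C7 bromide next to N8–H, and by using only a small excess of alkyne. The tertiary alcohol arrives intact with the alkyne, and N8–H, the basic N1 and the prenyl alkene should be spectators under amine base.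

**Compound list**

1 | 4-bromo-3-nitroanisole (1-bromo-4-methoxy-2-nitrobenzene) | COc1ccc(Br)c([N+](=O)[O-])c1 | starting material
2 | 1-bromo-4-methoxy-2-nitrosobenzene | COc1ccc(Br)c(N=O)c1 | intermediate
3 | 7-bromo-4-methoxy-1H-indole | COc1ccc(Br)c2[nH]ccc12 | intermediate
4 | 2-(7-bromo-4-methoxy-1H-indol-3-yl)-2-oxoacetyl chloride | COc1ccc(Br)c2[nH]cc(C(=O)C(=O)Cl)c12 | intermediate
5 | 2-(7-bromo-4-methoxy-1H-indol-3-yl)-2-oxoacetamide | COc1ccc(Br)c2[nH]cc(C(=O)C(N)=O)c12 | intermediate
6 | 2-(7-bromo-4-methoxy-1H-indol-3-yl)ethan-1-amine | COc1ccc(Br)c2[nH]cc(CCN)c12 | intermediate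
7 | methyl N-[2-(7-bromo-4-methoxy-1H-indol-3-yl)ethyl]carbamate | COC(=O)NCCc1c[nH]c2c(Br)ccc(OC)c12 | intermediate
8 | 3-methylbut-2-en-1-ol (prenol) | CC(C)=CCO | starting material
9 | methyl 3-methylbut-2-en-1-yl carbonate | CC(C)=CCOC(=O)OC | intermediate
10 | methyl N-{2-[(3S)-7-bromo-4-methoxy-3-(3-methylbut-2-en-1-yl)-3H-indol-3-yl]ethyl}carbamate | CC(C)=CC[C@@]1(CCNC(=O)OC)C=Nc2c(Br)ccc(OC)c21 | intermediate
11 | methyl (3aS,8aS)-7-bromo-4-methoxy-3a-(3-methylbut-2-en-1-yl)-3,3a,8,8a-tetrahydropyrrolo[2,3-b]indole-1(2H)-carboxylate | CC(C)=CC[C@@]12CCN(C(=O)OC)[C@@H]1Nc1c(Br)ccc(OC)c12 | intermediate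
12 | (3aS,8aS)-7-bromo-4-methoxy-1-methyl-3a-(3-methylbut-2-en-1-yl)-1,2,3,3a,8,8a-hexahydropyrrolo[2,3-b]indole | CC(C)=CC[C@@]12CCN(C)[C@@H]1Nc1c(Br)ccc(OC)c12 | intermediate
13 | (3aS,8aS)-7-bromo-1-methyl-3a-(3-methylbut-2-en-1-yl)-1,2,3,3a,8,8a-hexahydropyrrolo[2,3-b]indol-4-ol | CC(C)=CC[C@@]12CCN(C)[C@@H]1Nc1c(Br)ccc(O)c12 | intermediate
14 | (3aS,8aS)-7-bromo-5-iodo-1-methyl-3a-(3-methylbut-2-en-1-yl)-1,2,3,3a,8,8a-hexahydropyrrolo[2,3-b]indol-4-ol | CC(C)=CC[C@@]12CCN(C)[C@@H]1Nc1c(Br)cc(I)c(O)c12 | intermediate
15 | 2-methylbut-3-yn-2-ol | CC(C)(O)C#C | starting material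
16 | (3aS,8aS)-7-bromo-5-(3-hydroxy-3-methylbut-1-yn-1-yl)-1-methyl-3a-(3-methylbut-2-en-1-yl)-1,2,3,3a,8,8a-hexahydropyrrolo[2,3-b]indol-4-ol | CC(C)=CC[C@@]12CCN(C)[C@@H]1Nc1c(Br)cc(C#CC(C)(C)O)c(O)c12 | intermediate
17 | target: (3aS,8aS)-7-bromo-1-methyl-3a-prenyl-hexahydropyrrolo[2,3-b]indole with a furan fused through O at C4 and carbon at C5, bearing 2-hydroxyprop-2-yl on furan C2 | CC(C)=CC[C@@]12CCN(C)[C@@H]1Nc1c(Br)cc3cc(C(C)(C)O)oc3c12 | target

**Step count**

Total: 10 steps. Longest linear sequence: 9 steps (steps 1–4 and 6–10); step 5 is a one-step side branch.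

**Steps most likely to fail**

Step 6. Attack through C3 is slowed by the peri methoxy group at C4, so N-prenylation or poor discrimination between the two indole faces may take over. The fallback sets out from 7 and returns at 11. Compound 7 is first allylated enantioselectively at C3 with allyl alcohol, 9-hexyl-9-BBN, Pd2(dba)3 and a C2-symmetric diaminocyclohexane-derived bisphosphine ligand in CH2Cl2 at rt. The smaller allyl electrophile and the borane bound to the indole nitrogen should ease C3 attack, and the product cyclises as before to methyl (3aS,8aS)-3a-allyl-7-bromo-4-methoxy-3,3a,8,8a-tetrahydropyrrolo[2,3-b]indole-1(2H)-carboxylate F1. Cross-metathesis of the terminal alkene with 2-methylbut-2-ene (second-generation Ru–NHC catalyst, CH2Cl2, 40 °C) then converts allyl into prenyl and gives 11.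

Step 10. Oxidative addition may also occur at the C7–Br bond once the mixture is warmed for ring closure; the alkyne may dimerise oxidatively; or the ring closure may stall at the alkynylphenol. The fallback sets out from 14 and 15 and returns at 17. Alkyne 15 is converted with CuI in aqueous ammonia/ethanol into copper(I) 3-hydroxy-3-methylbut-1-yn-1-ide F2. Heating F2 with 14 in pyridine at 110 °C under nitrogen (Castro–Stephens coupling) should form the C5–alkyne bond and close the furan in the same operation. No palladium is present, so the aryl bromide is not at risk.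

Step 8. The thiolate may attack the aryl bromide (substitution or reduction), or demethylation next to the quaternary centre may stall at temperatures the aminal tolerates. The fallback sets out from 7 and returns at 13 by exchanging the protecting group before the prenyl group is present. BBr3 in CH2Cl2 (−78 → 0 °C) cleaves the methyl ether of 7 to methyl N-[2-(7-bromo-4-hydroxy-1H-indol-3-yl)ethyl]carbamate F3. TIPSCl/imidazole in DMF gives methyl N-[2-(7-bromo-4-triisopropylsilyloxy-1H-indol-3-yl)ethyl]carbamate F4. Prenylation with 9 under the conditions of step 6 gives methyl (3aS,8aS)-7-bromo-3a-(3-methylbut-2-en-1-yl)-4-triisopropylsilyloxy-3,3a,8,8a-tetrahydropyrrolo[2,3-b]indole-1(2H)-carboxylate F5. Red-Al as in step 7 gives (3aS,8aS)-7-bromo-1-methyl-3a-(3-methylbut-2-en-1-yl)-4-triisopropylsilyloxy-1,2,3,3a,8,8a-hexahydropyrrolo[2,3-b]indole F6. Any silyl ether that survives the hydride is removed with TBAF in THF at 0 °C to give 13.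

**Further compounds**

F1 | step 6 | methyl (3aS,8aS)-3a-allyl-7-bromo-4-methoxy-3,3a,8,8a-tetrahydropyrrolo[2,3-b]indole-1(2H)-carboxylate | C=CC[C@@]12CCN(C(=O)OC)[C@@H]1Nc1c(Br)ccc(OC)c12
F2 | step 10 | copper(I) 3-hydroxy-3-methylbut-1-yn-1-ide | CC(C)(O)C#C[Cu]
F3 | step 8 | methyl N-[2-(7-bromo-4-hydroxy-1H-indol-3-yl)ethyl]carbamate | COC(=O)NCCc1c[nH]c2c(Br)ccc(O)c12
F4 | step 8 | methyl N-[2-(7-bromo-4-triisopropylsilyloxy-1H-indol-3-yl)ethyl]carbamate | COC(=O)NCCc1c[nH]c2c(Br)ccc(O[Si](C(C)C)(C(C)C)C(C)C)c12
F5 | step 8 | methyl (3aS,8aS)-7-bromo-3a-(3-methylbut-2-en-1-yl)-4-triisopropylsilyloxy-3,3a,8,8a-tetrahydropyrrolo[2,3-b]indole-1(2H)-carboxylate | CC(C)=CC[C@@]12CCN(C(=O)OC)[C@@H]1Nc1c(Br)ccc(O[Si](C(C)C)(C(C)C)C(C)C)c12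
F6 | step 8 | (3aS,8aS)-7-bromo-1-methyl-3a-(3-methylbut-2-en-1-yl)-4-triisopropylsilyloxy-1,2,3,3a,8,8a-hexahydropyrrolo[2,3-b]indole | CC(C)=CC[C@@]12CCN(C)[C@@H]1Nc1c(Br)ccc(O[Si](C(C)C)(C(C)C)C(C)C)c12
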